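**Retrosynthetic overview**

1. Target 17 ⇐ triol 14 (acylation of the only secondary hydroxyl, C6) ⇐ dienediol 12 (hydroxyl-directed epoxidation of C7=C8, hydride opening) ⇐ ketol 11 (anti reduction directed by the C4 hydroxyl).
2. Key disconnection: bonds C4–C5 and C4–isopropyl of the five-membered ring (C1–C2–C3–C4–C5); 11 ⇐ monocyclic dienone ester 7 by Dieckmann closure, O-silylation, isopropyl addition and unmasking in one flask.
3. Enabling feature: the oxygens on C4 and C6 stand 1,3 across the ring-fusion carbon C5, so the ring can be closed as a β-dicarbonyl. C5 is the only enolisable α-carbon of the dienone and stays trigonal until C4 is set, so C4, C5, C6 and C8 are all relayed from the quaternary C1.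
4. 7 ⇐ 3-methylcyclohept-2-en-1-one 1: asymmetric conjugate addition sets C1; chain cleavage to the ester and three oxidation-level adjustments build C7=C8(CH3)–C9=C10.
5. Ring order: the seven-membered ring comes with 1; the five-membered ring is closed last, in step 6.

Key step: step 6

Remark: bicyclic compounds are named as daucanes (C1 = methyl-bearing ring-fusion carbon, C2/C3 = CH2, C4 = isopropyl-bearing carbon, C5 = ring-fusion CH, C6–C10 round the seven-membered ring, C8 methyl-bearing); β is the face of the C1 methyl group, and absolute configuration is that of the SMILES strings.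
Remark: for the chiral copper catalyst in step 1, the ligand enantiomer that gives (S)-2 is the one to be used.

**Route**

Step 1
Reactants: 1 3-methylcyclohept-2-en-1-one
Product: 2 (S)-3-(but-3-en-1-yl)-3-methylcycloheptan-1-one
Conditions: CH2=CHCH2CH2MgBr, Cu(OTf)2 (3 mol %), the appropriate enantiomer of trans-4,5-diphenyl-1,3-bis(2,4,6-trimethylbenzyl)imidazolinium chloride (4 mol %), Et2O, −30 °C; aq. HCl
Reagents that add atoms: but-3-en-1-ylmagnesium bromide (C=CCC[Mg]Br)
Why: NHC–copper-catalysed asymmetric conjugate addition of a Grignard reagent to a β-methyl cyclic enone, in which the chiral copper complex selects the enone face and so creates the quaternary centre C1 as (S); material that is not fully enantiopure should be upgradable by crystallisation of a later solid such as triol 14.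

Step 2
Reactants: 2 (S)-3-(but-3-en-1-yl)-3-methylcycloheptan-1-one
Product: 3 methyl 3-[(1S)-1-methyl-3-oxocycloheptyl]propanoate
Conditions: O3, NaOH, MeOH/CH2Cl2, −78 °C
Reagents that add atoms: ozone ([O-][O+]=O); methanol (CO)
Why: ozonolysis of the terminal alkene in methanolic NaOH, where carbonyl oxide and aldehyde hemiacetal are both oxidised to the methyl ester, shortens the chain by one carbon while the saturated ketone is inert and no stereocentre is touched.

Step 3
Reactants: 3 methyl 3-[(1S)-1-methyl-3-oxocycloheptyl]propanoate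
Product: 4 methyl 3-[(1S)-1-methyl-3-oxocyclohept-4-en-1-yl]propanoate
Conditions: IBX, DMSO, 70 °C
Reagents that add atoms: none
Why: IBX dehydrogenation of the ketone through its enol can only place the double bond between C7 and C8, because the other α-carbon (C5) is attached to the quaternary C1, and the ester is not enolised.

Step 4
Reactants: 4 methyl 3-[(1S)-1-methyl-3-oxocyclohept-4-en-1-yl]propanoate
Product: 6 methyl 3-[(1S)-1,5-dimethyl-3-oxocyclohept-4-en-1-yl]propanoate, via trimethylsilyl enol ether 5 (not isolated)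
Conditions: Me2CuLi, Me3SiCl, THF, −78 °C; then Pd(OAc)2, MeCN, 23 °C
Reagents that add atoms: lithium dimethylcuprate ([Li+].C[Cu-]C)
Why: Gilman cuprate conjugate addition places the methyl group on C8 and the enolate is trapped as its silyl enol ether, which Saegusa–Ito oxidation returns to the enone so that the transient C8 stereocentre is erased.

Step 5
Reactants: 6 methyl 3-[(1S)-1,5-dimethyl-3-oxocyclohept-4-en-1-yl]propanoate
Product: 7 methyl 3-[(1S)-1,5-dimethyl-3-oxocyclohepta-4,6-dien-1-yl]propanoate
Conditions: chloranil, t-BuOH, reflux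
Reagents that add atoms: none
Why: quinone dehydrogenation of the dienol of a β,β-disubstituted enone at the γ,δ-position (the reaction that turns 4-en-3-ones into 4,6-dien-3-ones) should give the linear dienone C6(=O)–C7=C8–C9=C10, the α′,β′ alternative being impossible because C1 is quaternary.

Step 6
Reactants: 7 methyl 3-[(1S)-1,5-dimethyl-3-oxocyclohepta-4,6-dien-1-yl]propanoate
Product: 11 4β-hydroxy-5αH-dauca-7,9-dien-6-one, via lithium diketonate 8 (not isolated), via triethylsilyl dienol ether 9 (not isolated), via tertiary carbinol 10 (not isolated)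
Conditions: LiN(SiMe3)2 (2.1 equiv), THF, −78 → 0 °C; Et3SiCl, −78 → 0 °C; i-PrMgCl/CeCl3, THF, −78 °C; AcOH then Bu4NF, −78 → 23 °C
Reagents that add atoms: isopropylmagnesium chloride (CC(C)[Mg]Cl)
Why: LiN(SiMe3)2 removes a hydrogen from C5, the only enolisable carbon α to the dienone carbonyl (C7 is vinylic, C1 quaternary), and the enolate acylates the tethered ester carbon C4 in a Dieckmann condensation (5-exo-trig, enolexo), which closes the five-membered ring C1–C2–C3–C4–C5 and is driven by formation of diketonate 8. O-Silylation then gives 9, in which C5 is trigonal and the bicycle flat; the enol that is exocyclic to the five-membered and endocyclic to the seven-membered ring (silicon on the C6 oxygen) is the favoured one and the two O-silyl isomers can interconvert by 1,5-silyl shift, so the nucleophile meets the more electrophilic and less hindered cyclopentanone carbonyl C4. The isopropylcerium reagent adds 1,2 to C4, as in a Stork–Danheiser addition to a β-oxy enone (cerium suppresses enolisation and β-hydride reduction), from the α face, anti to the pseudo-axial C1 methyl group that stands 1,3 to C4, and this sets C4 (hydroxyl β, isopropyl α). Buffered fluoride unmasks the C6 ketone without ionising the tertiary allylic alcohol, and C5 is protonated to, or epimerises through the enol to, the trans-fused ketol, the only C5 epimer in which the isopropyl group is anti to C6 and the C4 hydroxyl can hydrogen-bond to the C6 carbonyl. The step thus needs site selectivity (C4 against C6), facial selectivity at C4 and survival of the β-hydroxy ketone; these should be secured by the enol preference with its silyl shuttle, by the angular methyl group and by the cold buffered work-up.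

Step 7
Reactants: 11 4β-hydroxy-5αH-dauca-7,9-dien-6-one
Product: 12 5αH-dauca-7,9-diene-4β,6α-diol
Conditions: Me4NBH(OAc)3, AcOH/MeCN, −30 °C
Reagents that add atoms: none
Why: Evans–Saksena reduction, in which the C4 hydroxyl exchanges onto boron and delivers hydride intramolecularly to the β face of the C6 carbonyl (the face it shares with the C4 oxygen and the angular methyl), should give the 1,3-anti diol with the 6α hydroxyl that external hydride, attacking the open α face, would not give.

Step 8
Reactants: 12 5αH-dauca-7,9-diene-4β,6α-diol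
Product: 13 7α,8α-epoxy-5αH-dauc-9-ene-4β,6α-diol
Conditions: VO(acac)2 (cat.), t-BuOOH, CH2Cl2, 0 °C
Reagents that add atoms: tert-butyl hydroperoxide (CC(C)(C)OO)
Why: vanadium-catalysed hydroxyl-directed epoxidation attacks the only alkene that is allylic to a hydroxyl group (C7=C8) and delivers oxygen syn to the C6 hydroxyl, that is to the α face, which fixes C8 (C–O α, methyl β).

Step 9
Reactants: 13 7α,8α-epoxy-5αH-dauc-9-ene-4β,6α-diol
Product: 14 5αH-dauc-9-ene-4β,6α,8α-triol
Conditions: LiAlH4, THF, 0 → 23 °C
Reagents that add atoms: none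
Why: hydride opening of the trisubstituted epoxide by SN2 attack at the secondary carbon C7, anti to the epoxide oxygen, leaves the C8–O bond and its configuration untouched and gives the tertiary allylic alcohol, SN2′ attack at C10 being blocked by the adjacent quaternary C1.

Step 10
Reactants: 14 5αH-dauc-9-ene-4β,6α,8α-triol; 15 4-acetoxybenzoic acid
Product: 16 4β,8α-dihydroxy-5αH-dauc-9-en-6α-yl 4-acetoxybenzoate
Conditions: DIC, DMAP (cat.), CH2Cl2, 23 °C
Reagents that add atoms: none
Why: Steglich esterification should acylate only the secondary hydroxyl at C6, the tertiary hydroxyls at C4 and C8 being unreactive under these conditions, and no stereocentre is affected.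

Step 11
Reactants: 16 4β,8α-dihydroxy-5αH-dauc-9-en-6α-yl 4-acetoxybenzoate
Product: 17 4β,8α-dihydroxy-5αH-dauc-9-en-6α-yl 4-hydroxybenzoate
Conditions: K2CO3 (cat.), MeOH, 0 °C
Reagents that add atoms: none
Why: base-catalysed transesterification cleaves the phenyl acetate far faster than the hindered secondary benzoate, which is deactivated further once the phenoxide has formed, and so releases the free phenol.

**Compound list**

1 | 3-methylcyclohept-2-en-1-one | CC1=CC(=O)CCCC1 | starting material
2 | (S)-3-(but-3-en-1-yl)-3-methylcycloheptan-1-one | C=CCC[C@]1(C)CCCCC(=O)C1 | intermediate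
3 | methyl 3-[(1S)-1-methyl-3-oxocycloheptyl]propanoate | COC(=O)CC[C@]1(C)CCCCC(=O)C1 | intermediate
4 | methyl 3-[(1S)-1-methyl-3-oxocyclohept-4-en-1-yl]propanoate | COC(=O)CC[C@]1(C)CCC=CC(=O)C1 | intermediate
5 | methyl 3-[(1S)-1,5-dimethyl-3-(trimethylsilyloxy)cyclohept-3-en-1-yl]propanoate (both epimers at the methyl-bearing ring carbon) | COC(=O)CC[C@]1(C)CCC(C)C=C(O[Si](C)(C)C)C1 | intermediate
6 | methyl 3-[(1S)-1,5-dimethyl-3-oxocyclohept-4-en-1-yl]propanoate | COC(=O)CC[C@]1(C)CCC(C)=CC(=O)C1 | intermediate
7 | methyl 3-[(1S)-1,5-dimethyl-3-oxocyclohepta-4,6-dien-1-yl]propanoate | COC(=O)CC[C@]1(C)C=CC(C)=CC(=O)C1 | intermediate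
8 | lithium (3aR)-3a,6-dimethyl-1-oxo-1,2,3,3a-tetrahydroazulen-8-olate (C4 ketone, C6 enolate, C5 trigonal) | O=C1CC[C@]2(C)C=CC(C)=CC([O-])=C21.[Li+] | intermediate
9 | (3aR)-3a,6-dimethyl-8-(triethylsilyloxy)-3,3a-dihydroazulen-1(2H)-one | O=C1CC[C@]2(C)C=CC(C)=CC(O[Si](CC)(CC)CC)=C21 | intermediate
10 | 6-(triethylsilyloxy)dauca-5,7,9-trien-4β-ol (isopropyl α) | CC(C)[C@]1(O)CC[C@]2(C)C=CC(C)=CC(O[Si](CC)(CC)CC)=C21 | intermediate
11 | 4β-hydroxy-5αH-dauca-7,9-dien-6-one (trans-fused) | CC(C)[C@]1(O)CC[C@]2(C)C=CC(C)=CC(=O)[C@H]21 | intermediate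
12 | 5αH-dauca-7,9-diene-4β,6α-diol | CC(C)[C@]1(O)CC[C@]2(C)C=CC(C)=C[C@H](O)[C@H]21 | intermediate
13 | 7α,8α-epoxy-5αH-dauc-9-ene-4β,6α-diol | CC(C)[C@]1(O)CC[C@]2(C)C=C[C@]3(C)O[C@@H]3[C@H](O)[C@H]21 | intermediate
14 | 5αH-dauc-9-ene-4β,6α,8α-triol | CC(C)[C@]1(O)CC[C@]2(C)C=C[C@](C)(O)C[C@H](O)[C@H]21 | intermediate
15 | 4-acetoxybenzoic acid | CC(=O)Oc1ccc(cc1)C(=O)O | starting material
16 | 4β,8α-dihydroxy-5αH-dauc-9-en-6α-yl 4-acetoxybenzoate | CC(C)[C@]1(O)CC[C@]2(C)C=C[C@](C)(O)C[C@H](OC(=O)c3ccc(OC(C)=O)cc3)[C@H]21 | intermediate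
17 | 4β,8α-dihydroxy-5αH-dauc-9-en-6α-yl 4-hydroxybenzoate (CNP0280165.4) | CC(C)[C@]1(O)CC[C@]2(C)C=C[C@](C)(O)C[C@H](OC(=O)c3ccc(O)cc3)[C@H]21 | target

**Step count and risks**

Total step count: 11. Longest linear sequence: 11 steps (1 → 17; 15 is bought).

Most likely to fail, in this order:

Step 6. What may go wrong: attack of the isopropyl nucleophile at the C6 carbon or on the β face of C4, valence isomerisation of the cross-conjugated trienolate before it is acylated, or loss of the new tertiary hydroxyl during unmasking. The fallback sets out from 7 and comes back at 11; it introduces the C4 oxygen by hydroxyl-directed epoxidation instead of carbonyl addition. Saponification (LiOH, THF/H2O) gives 3-[(1S)-1,5-dimethyl-3-oxocyclohepta-4,6-dien-1-yl]propanoic acid F1. Its acid chloride ((COCl)2, cat. DMF) is coupled with i-PrZnBr under Pd(PPh3)4 catalysis (Negishi acylation, which leaves the dienone alone) to give (6S)-3,6-dimethyl-6-(4-methyl-3-oxopentyl)cyclohepta-2,4-dien-1-one F2. KOt-Bu in t-BuOH closes the five-membered ring by intramolecular aldol condensation to dauca-4,7,9-trien-6-one F3, in which C4 and C5 are both trigonal. Luche reduction (NaBH4, CeCl3, MeOH, −78 °C; hydride anti to the angular methyl) gives dauca-4,7,9-trien-6β-ol F4. VO(acac)2/t-BuOOH should epoxidise the tetrasubstituted, non-conjugated C4=C5 bond syn to the 6β hydroxyl, giving 4β,5β-epoxydauca-7,9-dien-6β-ol F5. Dess–Martin oxidation gives 4β,5β-epoxydauca-7,9-dien-6-one F6, and SmI2 (THF/MeOH, −90 °C) cleaves the C5–O bond of the epoxy ketone, the enolate being protonated to the trans-fused ketol 11.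

Step 7. What may go wrong: slow ligand exchange at the hindered tertiary hydroxyl, so that hydride is not delivered internally and facial selectivity is poor or the ketone is not reduced. The fallback sets out from 11 and comes back at 12; it uses inversion instead of directed delivery. NaBH4 (MeOH, −40 °C) attacks the open α face and gives 5αH-dauca-7,9-diene-4β,6β-diol F7. A Mitsunobu reaction (PPh3, DIAD, 4-nitrobenzoic acid) inverts C6 to 4β-hydroxy-5αH-dauca-7,9-dien-6α-yl 4-nitrobenzoate F8, and K2CO3/MeOH removes the ester to give 12.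

Step 5. What may go wrong: incomplete hydride abstraction, Diels–Alder trapping of the dienol by the quinone, or over-oxidation. The fallback sets out from 6 and comes back at 7. t-BuMe2SiOTf/Et3N gives the extended (thermodynamic) silyl dienol ether methyl 3-[(1R)-3-(tert-butyldimethylsilyloxy)-1,5-dimethylcyclohepta-3,5-dien-1-yl]propanoate F9, and Saegusa–Ito oxidation with Pd(OAc)2 in MeCN introduces the C9=C10 double bond to give 7.

**Further compounds**

F1 | step 6 | 3-[(1S)-1,5-dimethyl-3-oxocyclohepta-4,6-dien-1-yl]propanoic acid | OC(=O)CC[C@]1(C)C=CC(C)=CC(=O)C1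
F2 | step 6 | (6S)-3,6-dimethyl-6-(4-methyl-3-oxopentyl)cyclohepta-2,4-dien-1-one | CC(C)C(=O)CC[C@]1(C)C=CC(C)=CC(=O)C1
F3 | step 6 | dauca-4,7,9-trien-6-one | CC(C)C1=C2C(=O)C=C(C)C=C[C@@]2(C)CC1
F4 | step 6 | dauca-4,7,9-trien-6β-ol | CC(C)C1=C2[C@H](O)C=C(C)C=C[C@@]2(C)CC1
F5 | step 6 | 4β,5β-epoxydauca-7,9-dien-6β-ol | CC(C)[C@]13CC[C@]2(C)C=CC(C)=C[C@@H](O)[C@@]21O3
F6 | step 6 | 4β,5β-epoxydauca-7,9-dien-6-one | CC(C)[C@]13CC[C@]2(C)C=CC(C)=CC(=O)[C@@]21O3
F7 | step 7 | 5αH-dauca-7,9-diene-4β,6β-diol | CC(C)[C@]1(O)CC[C@]2(C)C=CC(C)=C[C@@H](O)[C@H]21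
F8 | step 7 | 4β-hydroxy-5αH-dauca-7,9-dien-6α-yl 4-nitrobenzoate | CC(C)[C@]1(O)CC[C@]2(C)C=CC(C)=C[C@H](OC(=O)c3ccc(cc3)[N+](=O)[O-])[C@H]21
F9 | step 5 | methyl 3-[(1R)-3-(tert-butyldimethylsilyloxy)-1,5-dimethylcyclohepta-3,5-dien-1-yl]propanoate | COC(=O)CC[C@]1(C)CC=C(C)C=C(O[Si](C)(C)C(C)(C)C)C1
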